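At late times the maple, alder and birch readings stand still, so we compare what each run ends with.

| setting | maple | alder | birch | gamma | delta | alpha |
|---|---|---|---|---|---|---|
| D | 0.20 M | 0.20 M | 0.20 M | 0.20 M | 0.20 M | 0.20 M (fed, over 2.5 d) |
| X | 0.20 M | 0.10 M | 0.40 M | 0.200 M (fed, over 2.5 d) | 0.200 M | 0.200 M |
| remark | run made earlier | run made earlier | run made earlier | all else is in the flask from the start; the feed brings no volume worth counting | everything together at the start | all else is in the flask from the start; the feed brings no volume worth counting |
| time |  |  |  | 3.0 d | 3.0 d | 3.0 d |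

| run | time / d | Q / % | E / % |
|---|---|---|---|
| maple | 0.250 | 30.0 | 50.6 |
| maple | 0.500 | 38.6 | 51.3 |
| maple | 1.25 | 40.0 | 49.7 |
| maple | 3.00 | 38.3 | 49.6 |
| alder | 0.833 | 44.7 | 25.7 |
| alder | 1.67 | 45.2 | 25.2 |
| alder | 2.50 | 45.2 | 24.8 |
| alder | 4.00 | 44.2 | 26.8 |
| birch | 0.250 | 24.7 | 68.8 |
| birch | 0.625 | 25.9 | 68.7 |
| birch | 1.67 | 25.3 | 69.1 |
| birch | 4.00 | 27.8 | 70.8 |

(scatter of a reading: 1 percentage point)

- in percentages every species weighs as the D in it: one Q counts as two

- the flask with the highest amount of Q, in percent of the D charged ("all alike" if they lie within 1.5 percentage points) (gamma / delta / alpha / all alike)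
- final Q, as a percentage of the D charged, in gamma
- final Q, as a percentage of the D charged, in delta
- final Q, as a percentage of the D charged, in alpha

First question: how much D stands in neither E nor Q? Averaged over the last three readings, this gap is 4.13% in birch, 10.8% in maple and 29.5% in alder. X falls by a factor of 2.00 at each step of that series, and the gap grows by about 2.73.

Second question: how does the D found in E and Q divide? We take the equal-charge run as our zero: the last three maple readings give 0.437 for the split, which is Q divided by Q plus E (a selectivity). It is 0.637 in alder and 0.275 in birch.

Third question: what do the feeds do? Maple is flat by 0.500 d, and by then gamma has received 0.0400 M of X, less than the 0.0500 M of one more step below alder. Carrying the gap one more step, we reckon 19.5% of the D in E and Q, so our estimate for gamma is Q of 8.52% to 12.4%. We treat alpha like birch, which gives 26.4% to 41.9%, with the middle at 34.1%. We expect delta to repeat maple's readings at 39.0%, above that middle, so we name delta, narrowly.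

The forecast differs: gamma highest, with 62%, 39% and 2% for gamma, delta and alpha, saying of gamma that “D sits almost without X”.

The flasks give delta highest, with 12.2%, 38.1% and 36.4%.

    D + X ⇌ E + L (K = 1.40, k = 342 /M/h)
    L → G (k = 0.427 /h)
    D + E → Q (k = 1.25 /M/h)
    2 D → J (k = 0.913 /M/h)

Gamma's split is 0.404, close to maple's 0.437, while its J stands at 69.8%. The neighbouring flask is gamma with 0.050 M of X. It ends with 82.9% as J and 9.77% as E. Maple's split turns that E into Q of 7.58%, and the neighbouring flask holds 7.29%.

(The numbers in the tables come from a simulation for substances that don't exist, and the scatter is random.)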